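## Analysis of the target

The target is a resveratrol-type tetramer made of three 2,3-diaryl-2,3-dihydrobenzofurans. Ring B sits with C5 of its benzo ring on C2 of ring A, and ring C sits with C4 of its benzo ring on C3 of ring B. Ring A is also fused through C3, C3a and C4 to a seven-membered carbocycle. This carbocycle holds two carbons of a resorcinol ring (ring D, the aryl group on C3 of ring A) and two sp3 carbons: C-α, a CH carrying a 4-hydroxyphenyl group and bonded to ring D, and C-β, a CH–OH bonded to C4 of ring A. There are eight stereocentres. C2 and C3 of each dihydrofuran are trans and all three rings have the same absolute sense (2R,3R). The aryl group on C-α (R) and the hydroxyl on C-β (S) are trans, and the C-α aryl lies on the face opposite to C2 of ring A. The centres of ring A are separated from those of rings B and C by the benzo ring of ring B, so their relation must come from a reagent and not from the substrate. The molecule carries nine phenols and one benzylic alcohol, and each furan C2–O bond is a 4-oxybenzylic ether that ionises in acid next to electron-rich rings. Ring A is crowded, because C3 is flanked by the C4 substituent and by the ortho-substituted ring D, and the seven-membered ring has to be closed between two benzylic carbons. The strategy rests on one feature: C-α is para-hydroxybenzylic and therefore the exocyclic carbon of a latent para-quinone methide, and C-β is the carbon of an aryl aldehyde on C4 of ring A. Both are electrophiles, so they can only be joined after polarity reversal of the aldehyde.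

## Retrosynthetic reasoning

42 ⇒ 41 ⇒ 40. The eight aryl methyl ethers are cleaved last, because the free polyphenol is oxidation-prone and cannot be carried through base or organometallic steps. The carbinol at C-β is traced back to the ketone of 40, so that an equilibrating hydride transfer can set the trans alcohol.

40 ⇒ 39 ⇒ 38. The C-α–C-β bond is cut. It is the only bond of the seven-membered ring whose two ends are available in their natural oxidation states, as a quinone methide carbon and an aldehyde carbon, and cutting it leaves all four aromatic ring systems and seven stereocentres untouched. Cutting the bond from ring D to C-α or to C3 of ring A would require benzylic cations next to three acid-labile dihydrofurans. The forward step has to turn the aldehyde of 39 into an acyl anion that adds 1,6 to the quinone methide. This forms the ring, the bond and the C-α centre, and sets the 4-hydroxyphenyl group free without a deprotection. Quinone methide 39 has no blocking groups and is therefore released in the flask from the sulfone 38.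

38 ⇒ 37 ⇒ 35 ⇒ 32. The C–S bond comes from ionisation of a benzhydrol and capture by an arenesulfinate. The formyl carbon and C-α (with its aryl group, from aldehyde 33) are attached to two aryllithiums generated from the two bromides of 32. Both carbonyl carbons are introduced this late so that no aldehyde has to survive hydrazone formation or a metal carbene. The two bromides are told apart by the ortho-methoxy group that only the ring D bromide has.

32 ⇒ 31 ⇒ 29 ⇒ 8 + 28. In ring A the C2–C3 bond is cut. It joins the two stereocentres, and its removal turns ring A into a benzyl aryl ether, so that the two halves of the molecule are united by a plain O-alkylation of the phenol of hydrazone 8 with bromide 28. The forward reaction is an intramolecular C–H insertion of a donor/donor metal carbene. A chiral catalyst then fixes C3 of ring A independently of the remote centres of rings B and C, and acid moves C2 to the trans position.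

28 ⇒ 27 ⇒ 24. The benzylic bromide is a functional-group exchange from the aryl bromide of 24 (formylation, reduction, bromination). The bromide is the most robust placeholder for this carbon during the construction of ring B.

24 ⇒ 23 ⇒ 21 ⇒ 20 ⇒ 19 ⇒ 15 + 17. Ring B is opened at C2–C3 in the same way. The carbene carbon is the ketone carbon of 20, made by adding the aryllithium from 15 to aldehyde 17, whose 4-methoxybenzyl ether already holds C2 of ring B and its aryl group.

15 ⇒ 13 ⇒ 12 ⇒ 10 ⇒ 8 + 9. Ring C is again opened at C2–C3. Its precursor is the same hydrazone 8, here alkylated with 9. The extra bromine on the 3-aryl group, needed only for ring A, is removed after ring closure.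

8 ⇒ 7 ⇒ 6 ⇒ 5 ⇒ 2 + 3, and 2 ⇒ 1. Hydrazone 8 serves both resorcinol-derived rings A and C, which have the same absolute configuration. Its ketone carbon is joined to ring D by an aryl Grignard addition to aldehyde 3, and the phenol is freed by chelation-controlled demethylation next to the carbonyl. The hydrazone is made before O-alkylation because only the hydrogen-bonded ortho-hydroxy ketone keeps a carbonyl face open.

## Alternatives that were turned down

Alternative 1: The two bonds from aryl groups to C-β and to C-α would be made in one three-component step. An aryllithium (the future benzo ring of ring A) is added to an E-alkenyl boronic ester that carries ring D. The resulting ate complex is coupled with an anisyl triflate under Pd(OAc)2 and a MandyPhos-type ligand, giving the triaryl ethyl boronate A1 with aryl and boron anti. In its favour, it sets C-α and the future C-β under catalyst control in one convergent step. On this point it is stronger than the chosen route, which relies on the thermodynamic preference at C-α and on an equilibrating reduction at C-β. Against it, the alkenyl boronate carries a β-aryl group with an ortho substituent, so the metallate shift is slow and direct transmetallation competes. After A1 the seven-membered ring must still be closed by a cationic C–C bond formation at C3 of ring A, next to an oxidised benzylic carbon. Ring A with its two centres then has to be built afterwards in the right relation to rings B and C. In its place the chosen strategy offers ring closure and C–C bond formation in one step from groups in their natural oxidation state, a free phenol without deprotection, and only two steps after the key step.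

Alternative 2: The benzo ring of ring C would be built by a Danheiser benzannulation. A cyclobutenone on C3 of ring B opens on heating to a vinylketene, which combines with a siloxyalkyne to give the phenol A2, with the free hydroxyl next to the benzyl group and the second oxygen as a silyl ether. In its favour, the regiochemistry of the crowded resorcinol ring and the distinction of its two oxygens are settled by the mechanism, more securely than by the chelation-controlled demethylation used here. Against it, C3 of ring B is α to the four-ring carbonyl and benzylic, and can epimerise at the temperature of the ring opening. A2 still lacks C2 of ring C and both its stereocentres, which would have to be set by substrate control alone. The sequence is long and linear and does nothing for ring A or the cycloheptane. The chosen route takes the resorcinol rings ready-made from 1 and 3 and spends its steps on the bonds that carry stereochemistry.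

Alternative 3: Rings B and C would be closed together. CF3CO2H ionises both benzylic carbinols of the diol diphenol A4, and each cation is captured by its neighbouring phenol to give the bromide A3, which is the same compound as 24 of the route. In its favour, two rings form in one operation, both C2 centres end up trans whatever the carbinol configuration, and the step count to 24 would be lower. On step economy, and in avoiding hindered metal carbenes, it is stronger. Against it, A4 must already hold both diaryl-methine centres in the right absolute and relative configuration in an open chain, for which the step itself offers no control. Two cations are also formed in one molecule, with the 3,5-dimethoxyphenyl ring seven atoms away from the ring B cation. The chosen route sets each C3 by a chiral catalyst and uses acid only to epimerise one pre-formed ring at a time.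

Key step: step 24

Assumption: Rh2(R-PTAD)4, dirhodium tetrakis[(R)-(1-adamantyl)(N-phthalimido)acetate], is taken to give the (2S,3R) cis product in step 7. If the sense is the opposite, its commercial enantiomer is used, and the same enantiomer serves steps 14 and 19 because the three insertions are stereochemically homologous.

Note on names: "BC-5-yl" stands for the (2R,3R)-3-[(2R,3R)-3-(3,5-dimethoxyphenyl)-6-methoxy-2-(4-methoxyphenyl)-2,3-dihydro-1-benzofuran-4-yl]-2-(4-methoxyphenyl)-2,3-dihydro-1-benzofuran-5-yl group (rings B and C as in 24).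

## Route

Step 1
Reactants: 1 1-iodo-3,5-dimethoxybenzene
Product: 2 2-bromo-1-iodo-3,5-dimethoxybenzene
Conditions: NBS, MeCN, 0 °C → rt
Reagents that add atoms: N-bromosuccinimide O=C1CCC(=O)N1Br
Why: Electrophilic aromatic bromination; the position para to one methoxy group and ortho to iodine (C2, equivalent to C6) should react in preference to the more crowded C4 between the two methoxy groups, as in other 1-substituted 3,5-dimethoxybenzenes.

Step 2
Reactants: 2 2-bromo-1-iodo-3,5-dimethoxybenzene; 3 2-bromo-4,6-dimethoxybenzaldehyde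
Product: 5 (2-bromo-3,5-dimethoxyphenyl)(2-bromo-4,6-dimethoxyphenyl)methanol (racemic), via aryl Grignard reagent 4 (not isolated)
Conditions: iPrMgCl·LiCl, THF, −30 °C; then 3, −30 → 0 °C
Reagents that add atoms: none
Why: Iodine–magnesium exchange is much faster at C–I than at either C–Br bond and the ortho-bromoaryl Grignard reagent is stable below 0 °C; Grignard addition to the aldehyde gives the benzhydrol, whose configuration is lost in step 3.

Step 3
Reactants: 5 (2-bromo-3,5-dimethoxyphenyl)(2-bromo-4,6-dimethoxyphenyl)methanol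
Product: 6 (2-bromo-3,5-dimethoxyphenyl)(2-bromo-4,6-dimethoxyphenyl)methanone
Conditions: Dess–Martin periodinane, CH2Cl2, rt
Reagents that add atoms: none
Why: Dess–Martin oxidation of a hindered benzhydrol to the diaryl ketone; no other oxidisable group is present.

Step 4
Reactants: 6 (2-bromo-3,5-dimethoxyphenyl)(2-bromo-4,6-dimethoxyphenyl)methanone
Product: 7 (2-bromo-3,5-dimethoxyphenyl)(2-bromo-6-hydroxy-4-methoxyphenyl)methanone
Conditions: BCl3, CH2Cl2, −78 → 0 °C; H2O
Reagents that add atoms: none
Why: Chelation-controlled O-demethylation; only the methoxy group ortho to the carbonyl can form the six-membered boron chelate, so the para methoxy group and the two meta methoxy groups of the other ring should stay.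

Step 5
Reactants: 7 (2-bromo-3,5-dimethoxyphenyl)(2-bromo-6-hydroxy-4-methoxyphenyl)methanone
Product: 8 3-bromo-2-[(2-bromo-3,5-dimethoxyphenyl)(hydrazinylidene)methyl]-5-methoxyphenol (geometry at C=N not defined)
Conditions: N2H4·H2O, EtOH, 80 °C
Reagents that add atoms: hydrazine NN
Why: Hydrazone condensation is done on the free ortho-hydroxy ketone because the O–H···O=C hydrogen bond holds the carbonyl in the plane of the phenol ring and leaves one face open; after O-benzylation the 2,6-disubstituted ring would turn perpendicular and shield both faces.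

Step 6
Reactants: 8 3-bromo-2-[(2-bromo-3,5-dimethoxyphenyl)(hydrazinylidene)methyl]-5-methoxyphenol; 9 4-methoxybenzyl chloride
Product: 10 1-[(2-bromo-3,5-dimethoxyphenyl){2-bromo-4-methoxy-6-[(4-methoxyphenyl)methoxy]phenyl}methylidene]hydrazine
Conditions: Cs2CO3, DMF, 0 °C → rt
Reagents that add atoms: none
Why: Williamson ether synthesis; the caesium phenoxide is far more nucleophilic than the neutral, conjugated hydrazone NH2, so O-alkylation is expected.

Step 7
Reactants: 10 1-[(2-bromo-3,5-dimethoxyphenyl){2-bromo-4-methoxy-6-[(4-methoxyphenyl)methoxy]phenyl}methylidene]hydrazine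
Product: 12 (2S,3R)-4-bromo-3-(2-bromo-3,5-dimethoxyphenyl)-6-methoxy-2-(4-methoxyphenyl)-2,3-dihydro-1-benzofuran (cis), via diazo compound 11 (not isolated)
Conditions: MnO2, CH2Cl2, 0 °C, filter; Rh2(R-PTAD)4 (2 mol %), CH2Cl2, 0 °C → rt
Reagents that add atoms: none
Why: Oxidation of the hydrazone gives the diaryldiazomethane, and the dirhodium donor/donor carbene inserts into the benzylic C–H bond of the aryloxymethyl group through a five-membered transition state (intramolecular 1,5-C–H insertion); this reaction type gives cis 2,3-diaryl dihydrobenzofurans, with both new centres set by the chiral carboxylate ligands.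

Step 8
Reactants: 12 (2S,3R)-4-bromo-3-(2-bromo-3,5-dimethoxyphenyl)-6-methoxy-2-(4-methoxyphenyl)-2,3-dihydro-1-benzofuran
Product: 13 (2R,3R)-4-bromo-3-(2-bromo-3,5-dimethoxyphenyl)-6-methoxy-2-(4-methoxyphenyl)-2,3-dihydro-1-benzofuran (trans)
Conditions: CF3CO2H, CH2Cl2, 0 °C → rt
Reagents that add atoms: none
Why: Acid-mediated epimerisation; reversible heterolysis of the C2–O bond gives a 4-methoxybenzylic cation that the phenol recaptures, the trans isomer being the thermodynamic product; C3 is not touched, so the configuration set by the catalyst is kept there.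

Step 9
Reactants: 13 (2R,3R)-4-bromo-3-(2-bromo-3,5-dimethoxyphenyl)-6-methoxy-2-(4-methoxyphenyl)-2,3-dihydro-1-benzofuran
Product: 15 (2R,3R)-4-bromo-3-(3,5-dimethoxyphenyl)-6-methoxy-2-(4-methoxyphenyl)-2,3-dihydro-1-benzofuran, via aryllithium 14 (not isolated)
Conditions: n-BuLi (1.05 equiv), THF, −100 °C; MeOH
Reagents that add atoms: none
Why: Bromine–lithium exchange is kinetically and thermodynamically favoured at the bromide with an ortho-methoxy group (coordination and inductive stabilisation of the aryllithium) over the C4 bromide, which has none; protonation removes the bromine that was carried only to keep hydrazone 8 common to rings A and C.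

Step 10
Reactants: 16 5-bromo-2-hydroxybenzaldehyde; 9 4-methoxybenzyl chloride
Product: 17 5-bromo-2-[(4-methoxyphenyl)methoxy]benzaldehyde
Conditions: K2CO3, DMF, rt
Reagents that add atoms: none
Why: Williamson ether synthesis; the benzyl group put on here is not a protecting group but the future C2 of ring B with its 4-methoxyphenyl substituent.

Step 11
Reactants: 15 (2R,3R)-4-bromo-3-(3,5-dimethoxyphenyl)-6-methoxy-2-(4-methoxyphenyl)-2,3-dihydro-1-benzofuran; 17 5-bromo-2-[(4-methoxyphenyl)methoxy]benzaldehyde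
Product: 19 {5-bromo-2-[(4-methoxyphenyl)methoxy]phenyl}[(2R,3R)-3-(3,5-dimethoxyphenyl)-6-methoxy-2-(4-methoxyphenyl)-2,3-dihydro-1-benzofuran-4-yl]methanol (both carbinol epimers), via aryllithium 18 (not isolated)
Conditions: t-BuLi (2.05 equiv), THF, −78 °C; then 17, −78 °C
Reagents that add atoms: none
Why: Bromine–lithium exchange followed by 1,2-addition to the aldehyde; at −78 °C the carbonyl addition is much faster than exchange with the aryl bromide of 17, and the new carbinol centre is removed in step 12.

Step 12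
Reactants: 19 {5-bromo-2-[(4-methoxyphenyl)methoxy]phenyl}[(2R,3R)-3-(3,5-dimethoxyphenyl)-6-methoxy-2-(4-methoxyphenyl)-2,3-dihydro-1-benzofuran-4-yl]methanol
Product: 20 {5-bromo-2-[(4-methoxyphenyl)methoxy]phenyl}[(2R,3R)-3-(3,5-dimethoxyphenyl)-6-methoxy-2-(4-methoxyphenyl)-2,3-dihydro-1-benzofuran-4-yl]methanone
Conditions: Dess–Martin periodinane, CH2Cl2, rt
Reagents that add atoms: none
Why: Dess–Martin oxidation of the benzhydrol; the dihydrofuran, the ethers and the aryl bromide are inert to the periodinane.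

Step 13
Reactants: 20 {5-bromo-2-[(4-methoxyphenyl)methoxy]phenyl}[(2R,3R)-3-(3,5-dimethoxyphenyl)-6-methoxy-2-(4-methoxyphenyl)-2,3-dihydro-1-benzofuran-4-yl]methanone
Product: 21 hydrazone of 20, 1-({5-bromo-2-[(4-methoxyphenyl)methoxy]phenyl}[(2R,3R)-3-(3,5-dimethoxyphenyl)-6-methoxy-2-(4-methoxyphenyl)-2,3-dihydro-1-benzofuran-4-yl]methylidene)hydrazine
Conditions: N2H4·H2O, AcOH (cat.), EtOH, 80 °C
Reagents that add atoms: hydrazine NN
Why: Hydrazone condensation; here each aryl ring of the ketone has only one ortho substituent, so the carbonyl stays accessible and the ether can be in place beforehand.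

Step 14
Reactants: 21 hydrazone of 20
Product: 23 (2S,3R)-5-bromo-3-[(2R,3R)-3-(3,5-dimethoxyphenyl)-6-methoxy-2-(4-methoxyphenyl)-2,3-dihydro-1-benzofuran-4-yl]-2-(4-methoxyphenyl)-2,3-dihydro-1-benzofuran (ring B cis), via diazo compound 22 (not isolated)
Conditions: MnO2, CH2Cl2, 0 °C, filter; Rh2(R-PTAD)4 (2 mol %), CH2Cl2, 0 °C → rt
Reagents that add atoms: none
Why: The same oxidation and carbene 1,5-C–H insertion as in step 7, now into the CH2 of the 4-methoxybenzyl ether; the only other C–H bond near the carbene (C3–H of ring C) would give a four-membered ring, and the catalyst sets C3 of ring B.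

Step 15
Reactants: 23 (2S,3R)-5-bromo-3-[(2R,3R)-3-(3,5-dimethoxyphenyl)-6-methoxy-2-(4-methoxyphenyl)-2,3-dihydro-1-benzofuran-4-yl]-2-(4-methoxyphenyl)-2,3-dihydro-1-benzofuran
Product: 24 (2R,3R)-5-bromo-3-[(2R,3R)-3-(3,5-dimethoxyphenyl)-6-methoxy-2-(4-methoxyphenyl)-2,3-dihydro-1-benzofuran-4-yl]-2-(4-methoxyphenyl)-2,3-dihydro-1-benzofuran
Conditions: CF3CO2H, CH2Cl2, −20 → 0 °C
Reagents that add atoms: none
Why: The same acid-mediated C2 epimerisation as in step 8; recapture of the ion-paired cation by the phenol in a five-membered closure should be much faster than attack by the 3,5-dimethoxyphenyl ring of ring C, and ring C, already trans, only re-closes to itself.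

Step 16
Reactants: 24 (2R,3R)-5-bromo-3-[(2R,3R)-3-(3,5-dimethoxyphenyl)-6-methoxy-2-(4-methoxyphenyl)-2,3-dihydro-1-benzofuran-4-yl]-2-(4-methoxyphenyl)-2,3-dihydro-1-benzofuran
Product: 27 (BC-5-yl)methanol, via aryllithium 25 (not isolated), via aldehyde 26 (not isolated)
Conditions: t-BuLi (2.1 equiv), THF, −78 °C; DMF; then MeOH, NaBH4, 0 °C
Reagents that add atoms: N,N-dimethylformamide CN(C)C=O
Why: Bromine–lithium exchange, formylation with DMF and borohydride reduction of the aldehyde in the same flask; no other group reacts with the aryllithium or the hydride.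

Step 17
Reactants: 27 (BC-5-yl)methanol
Product: 28 5-(bromomethyl) derivative, (BC-5-yl)methyl bromide
Conditions: CBr4, PPh3, CH2Cl2, 0 °C
Reagents that add atoms: tetrabromomethane BrC(Br)(Br)Br
Why: Appel reaction under neutral conditions; the 4-alkoxybenzylic bromide is reactive and is used at once in step 18.

Step 18
Reactants: 8 3-bromo-2-[(2-bromo-3,5-dimethoxyphenyl)(hydrazinylidene)methyl]-5-methoxyphenol; 28 (BC-5-yl)methyl bromide
Product: 29 1-[(2-bromo-3,5-dimethoxyphenyl){2-bromo-4-methoxy-6-[(BC-5-yl)methoxy]phenyl}methylidene]hydrazine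
Conditions: Cs2CO3, DMF, 0 °C → rt
Reagents that add atoms: none
Why: Williamson ether synthesis that unites the two halves of the molecule; the phenoxide of 8, used in slight excess, should outrun the hydrazone nitrogen as in step 6.

Step 19
Reactants: 29 1-[(2-bromo-3,5-dimethoxyphenyl){2-bromo-4-methoxy-6-[(BC-5-yl)methoxy]phenyl}methylidene]hydrazine
Product: 31 (2S,3R)-4-bromo-3-(2-bromo-3,5-dimethoxyphenyl)-6-methoxy-2-(BC-5-yl)-2,3-dihydro-1-benzofuran (ring A cis), via diazo compound 30 (not isolated)
Conditions: MnO2, CH2Cl2, 0 °C, filter; Rh2(R-PTAD)4 (3 mol %), CH2Cl2, 0 → 40 °C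
Reagents that add atoms: none
Why: The same oxidation and carbene 1,5-C–H insertion, into the 4-alkoxybenzylic CH2 of the ether; the catalyst, not the remote centres of rings B and C, fixes C3 of ring A, and the reaction has been rehearsed on the same carbene in step 7.

Step 20
Reactants: 31 (2S,3R)-4-bromo-3-(2-bromo-3,5-dimethoxyphenyl)-6-methoxy-2-(BC-5-yl)-2,3-dihydro-1-benzofuran
Product: 32 (2R,3R)-4-bromo-3-(2-bromo-3,5-dimethoxyphenyl)-6-methoxy-2-(BC-5-yl)-2,3-dihydro-1-benzofuran (ring A trans)
Conditions: CF3CO2H, CH2Cl2, −20 → 0 °C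
Reagents that add atoms: none
Why: Acid-mediated C2 epimerisation as in steps 8 and 15; the cation at C2 of ring A is stabilised by the para oxygen of ring B, no nucleophilic ring can reach it in a ring of workable size, and rings B and C re-close to themselves.

Step 21
Reactants: 32 (2R,3R)-4-bromo-3-(2-bromo-3,5-dimethoxyphenyl)-6-methoxy-2-(BC-5-yl)-2,3-dihydro-1-benzofuran; 33 4-(tetrahydro-2H-pyran-2-yloxy)benzaldehyde
Product: 35 {2-[(2R,3R)-4-bromo-6-methoxy-2-(BC-5-yl)-2,3-dihydro-1-benzofuran-3-yl]-4,6-dimethoxyphenyl}[4-(tetrahydro-2H-pyran-2-yloxy)phenyl]methanol (epimers at the carbinol and acetal carbons), via aryllithium 34 (not isolated)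
Conditions: n-BuLi (1.05 equiv), THF, −100 °C; then 33, −100 → −78 °C
Reagents that add atoms: none
Why: Selective bromine–lithium exchange at the ring D bromide, which alone has an ortho-methoxy group (as rehearsed in step 9), then 1,2-addition to the aldehyde; this attaches C-α with its aryl group, and the carbinol configuration is irrelevant because the carbon becomes sp2 in step 24.

Step 22
Reactants: 35 {2-[(2R,3R)-4-bromo-6-methoxy-2-(BC-5-yl)-2,3-dihydro-1-benzofuran-3-yl]-4,6-dimethoxyphenyl}[4-(tetrahydro-2H-pyran-2-yloxy)phenyl]methanol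
Product: 37 (2R,3R)-3-(2-{hydroxy[4-(tetrahydro-2H-pyran-2-yloxy)phenyl]methyl}-3,5-dimethoxyphenyl)-6-methoxy-2-(BC-5-yl)-2,3-dihydro-1-benzofuran-4-carbaldehyde, via dilithio intermediate 36 (not isolated)
Conditions: t-BuLi (3.3 equiv), THF, −78 °C; DMF; aq. NH4Cl
Reagents that add atoms: N,N-dimethylformamide CN(C)C=O
Why: The first equivalent of base gives the lithium alkoxide, the remaining bromide on C4 of ring A is exchanged, and the aryllithium is formylated with DMF; the alkoxide and the acetal are inert.

Step 23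
Reactants: 37 (2R,3R)-3-(2-{hydroxy[4-(tetrahydro-2H-pyran-2-yloxy)phenyl]methyl}-3,5-dimethoxyphenyl)-6-methoxy-2-(BC-5-yl)-2,3-dihydro-1-benzofuran-4-carbaldehyde
Product: 38 (2R,3R)-3-{2-[(4-hydroxyphenyl)(4-methylbenzenesulfonyl)methyl]-3,5-dimethoxyphenyl}-6-methoxy-2-(BC-5-yl)-2,3-dihydro-1-benzofuran-4-carbaldehyde (both epimers at the sulfone carbon)
Conditions: TolSO2Na (sodium 4-methylbenzenesulfinate), AcOH/THF/H2O, 40 °C
Reagents that add atoms: sodium 4-methylbenzenesulfinate Cc1ccc(cc1)S(=O)[O-].[Na+]
Why: SN1 substitution; the benzhydrol, with ortho and para methoxy groups and a para-oxyphenyl group, ionises in acetic acid and the cation is captured at sulfur by the sulfinate, while the same medium hydrolyses the tetrahydropyranyl acetal; acetic acid is too weak to open the dihydrofurans.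

Step 24
Reactants: 38 (2R,3R)-3-{2-[(4-hydroxyphenyl)(4-methylbenzenesulfonyl)methyl]-3,5-dimethoxyphenyl}-6-methoxy-2-(BC-5-yl)-2,3-dihydro-1-benzofuran-4-carbaldehyde
Product: 40 octa-O-methyl cycloheptanone with free 4-hydroxyphenyl group on C-α (R) and ketone at C-β (rings A, B and C each 2R,3R), via para-quinone methide 39 (not isolated)
Conditions: cis-2-mesityl-5a,10b-dihydro-4H,6H-indeno[2,1-b][1,2,4]triazolo[4,3-d][1,4]oxazin-2-ium chloride (20 mol %, as the matched enantiomer), Cs2CO3 (2.5 equiv), THF, 4 Å MS, rt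
Reagents that add atoms: none
Why: Cs2CO3 deprotonates the phenol of 38, which expels sulfinate and releases the para-quinone methide 39 at low stationary concentration; the triazolylidene adds to the only aldehyde, proton transfer gives the Breslow intermediate, and its nucleophilic carbon attacks the exocyclic methide carbon (1,6-addition, Stetter-type), after which the alkoxide collapses to the ketone and frees the carbene. The closest known reaction type is the carbene-catalysed intermolecular 1,6-addition of aryl aldehydes to para-quinone methides, which gives α,α-diaryl ketones. The seven-membered ring closes in the 7-exo-trig mode, the attacked C=C lying outside the new ring, and aromatisation of the quinone methide to the phenolate makes the step irreversible. One stereocentre is formed, C-α; it is α to the new ketone and doubly benzylic, so under the carbonate it can equilibrate to the more stable epimer, expected to carry the 4-hydroxyphenyl group on the face opposite C2 of ring A (R), and the chiral carbene is chosen to favour the same face in the kinetic addition. The step needs the acyl anion to add to the methide faster than benzoin condensation, or addition of sulfinate or of the carbene to the methide, can take over. The substrate secures this: aldehyde and methide sit on the two ortho positions around C3 of ring A, so the intramolecular path is favoured over every bimolecular one, and the sulfone acts as a reservoir that keeps free quinone methide scarce.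

Step 25
Reactants: 40 octa-O-methyl cycloheptanone
Product: 41 octa-O-methyl trans carbinol, with C-α (R) and C-β (S) and the free 4-hydroxyphenyl group on C-α
Conditions: Al(OiPr)3, iPrOH, toluene, 90 °C
Reagents that add atoms: none
Why: Meerwein–Ponndorf–Verley reduction; reversible hydride transfer from isopropoxide on aluminium equilibrates the carbinol epimers (and, through the ketone, C-α), so the thermodynamic alcohol with hydroxyl and aryl trans is expected; nothing else in the molecule is reducible.

Step 26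
Reactants: 41 octa-O-methyl trans carbinol
Product: 42 target CNP0132116.1
Conditions: BBr3, CH2Cl2, −78 → 0 °C; MeOH, H2O
Reagents that add atoms: none
Why: Lewis-acid cleavage of the eight aryl methyl ethers (bromide attacks the methyl group of the boron-bound ether); the furan C2–O bonds can open reversibly but re-close to the trans rings, and the carbinol carbon sits on C4 of ring A, meta to both ring oxygens, so its ionisation is not assisted.

## Compound list

1 | 1-iodo-3,5-dimethoxybenzene | COc1cc(I)cc(OC)c1 | starting material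
2 | 2-bromo-1-iodo-3,5-dimethoxybenzene | COc1cc(I)c(Br)c(OC)c1 | intermediate
3 | 2-bromo-4,6-dimethoxybenzaldehyde | O=Cc1c(Br)cc(OC)cc1OC | starting material
4 | (2-bromo-3,5-dimethoxyphenyl)magnesium chloride | COc1cc([Mg]Cl)c(Br)c(OC)c1 | intermediate
5 | (2-bromo-3,5-dimethoxyphenyl)(2-bromo-4,6-dimethoxyphenyl)methanol (racemic) | OC(c1cc(OC)cc(OC)c1Br)c1c(Br)cc(OC)cc1OC | intermediate
6 | (2-bromo-3,5-dimethoxyphenyl)(2-bromo-4,6-dimethoxyphenyl)methanone | O=C(c1cc(OC)cc(OC)c1Br)c1c(Br)cc(OC)cc1OC | intermediate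
7 | (2-bromo-3,5-dimethoxyphenyl)(2-bromo-6-hydroxy-4-methoxyphenyl)methanone | O=C(c1cc(OC)cc(OC)c1Br)c1c(Br)cc(OC)cc1O | intermediate
8 | 3-bromo-2-[(2-bromo-3,5-dimethoxyphenyl)(hydrazinylidene)methyl]-5-methoxyphenol | NN=C(c1cc(OC)cc(OC)c1Br)c1c(Br)cc(OC)cc1O | intermediate
9 | 4-methoxybenzyl chloride | COc1ccc(CCl)cc1 | starting material
10 | 1-[(2-bromo-3,5-dimethoxyphenyl){2-bromo-4-methoxy-6-[(4-methoxyphenyl)methoxy]phenyl}methylidene]hydrazine | NN=C(c1cc(OC)cc(OC)c1Br)c1c(Br)cc(OC)cc1OCc1ccc(OC)cc1 | intermediate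
11 | 1-bromo-2-[(2-bromo-3,5-dimethoxyphenyl)(diazo)methyl]-5-methoxy-3-[(4-methoxyphenyl)methoxy]benzene | [N-]=[N+]=C(c1cc(OC)cc(OC)c1Br)c1c(Br)cc(OC)cc1OCc1ccc(OC)cc1 | intermediate
12 | (2S,3R)-4-bromo-3-(2-bromo-3,5-dimethoxyphenyl)-6-methoxy-2-(4-methoxyphenyl)-2,3-dihydro-1-benzofuran (cis) | Brc1cc(OC)cc2c1[C@@H](c1cc(OC)cc(OC)c1Br)[C@@H](c1ccc(OC)cc1)O2 | intermediate
13 | (2R,3R)-4-bromo-3-(2-bromo-3,5-dimethoxyphenyl)-6-methoxy-2-(4-methoxyphenyl)-2,3-dihydro-1-benzofuran (trans) | Brc1cc(OC)cc2c1[C@@H](c1cc(OC)cc(OC)c1Br)[C@H](c1ccc(OC)cc1)O2 | intermediate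
14 | aryllithium from 13, lithiated at C2 of the 3-aryl group | Brc1cc(OC)cc2c1[C@@H](c1cc(OC)cc(OC)c1[Li])[C@H](c1ccc(OC)cc1)O2 | intermediate
15 | (2R,3R)-4-bromo-3-(3,5-dimethoxyphenyl)-6-methoxy-2-(4-methoxyphenyl)-2,3-dihydro-1-benzofuran | Brc1cc(OC)cc2c1[C@@H](c1cc(OC)cc(OC)c1)[C@H](c1ccc(OC)cc1)O2 | intermediate
16 | 5-bromo-2-hydroxybenzaldehyde | O=Cc1cc(Br)ccc1O | starting material
17 | 5-bromo-2-[(4-methoxyphenyl)methoxy]benzaldehyde | O=Cc1cc(Br)ccc1OCc1ccc(OC)cc1 | intermediate
18 | aryllithium from 15, lithiated at C4 | [Li]c1cc(OC)cc2c1[C@@H](c1cc(OC)cc(OC)c1)[C@H](c1ccc(OC)cc1)O2 | intermediate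
19 | {5-bromo-2-[(4-methoxyphenyl)methoxy]phenyl}[(2R,3R)-3-(3,5-dimethoxyphenyl)-6-methoxy-2-(4-methoxyphenyl)-2,3-dihydro-1-benzofuran-4-yl]methanol (carbinol epimers) | OC(c1cc(Br)ccc1OCc1ccc(OC)cc1)c1cc(OC)cc2c1[C@@H](c1cc(OC)cc(OC)c1)[C@H](c1ccc(OC)cc1)O2 | intermediate
20 | {5-bromo-2-[(4-methoxyphenyl)methoxy]phenyl}[(2R,3R)-3-(3,5-dimethoxyphenyl)-6-methoxy-2-(4-methoxyphenyl)-2,3-dihydro-1-benzofuran-4-yl]methanone | O=C(c1cc(Br)ccc1OCc1ccc(OC)cc1)c1cc(OC)cc2c1[C@@H](c1cc(OC)cc(OC)c1)[C@H](c1ccc(OC)cc1)O2 | intermediate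
21 | hydrazone of 20 | NN=C(c1cc(Br)ccc1OCc1ccc(OC)cc1)c1cc(OC)cc2c1[C@@H](c1cc(OC)cc(OC)c1)[C@H](c1ccc(OC)cc1)O2 | intermediate
22 | diazo compound from 21 | [N-]=[N+]=C(c1cc(Br)ccc1OCc1ccc(OC)cc1)c1cc(OC)cc2c1[C@@H](c1cc(OC)cc(OC)c1)[C@H](c1ccc(OC)cc1)O2 | intermediate
23 | (2S,3R)-5-bromo-3-[(2R,3R)-3-(3,5-dimethoxyphenyl)-6-methoxy-2-(4-methoxyphenyl)-2,3-dihydro-1-benzofuran-4-yl]-2-(4-methoxyphenyl)-2,3-dihydro-1-benzofuran (ring B cis) | Brc1ccc2c(c1)[C@@H](c1cc(OC)cc3c1[C@@H](c1cc(OC)cc(OC)c1)[C@H](c1ccc(OC)cc1)O3)[C@@H](c1ccc(OC)cc1)O2 | intermediate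
24 | (2R,3R)-5-bromo-3-[(2R,3R)-3-(3,5-dimethoxyphenyl)-6-methoxy-2-(4-methoxyphenyl)-2,3-dihydro-1-benzofuran-4-yl]-2-(4-methoxyphenyl)-2,3-dihydro-1-benzofuran | Brc1ccc2c(c1)[C@@H](c1cc(OC)cc3c1[C@@H](c1cc(OC)cc(OC)c1)[C@H](c1ccc(OC)cc1)O3)[C@H](c1ccc(OC)cc1)O2 | intermediate
25 | (BC-5-yl)lithium | [Li]c1ccc2c(c1)[C@@H](c1cc(OC)cc3c1[C@@H](c1cc(OC)cc(OC)c1)[C@H](c1ccc(OC)cc1)O3)[C@H](c1ccc(OC)cc1)O2 | intermediate
26 | BC-5-carbaldehyde | O=Cc1ccc2c(c1)[C@@H](c1cc(OC)cc3c1[C@@H](c1cc(OC)cc(OC)c1)[C@H](c1ccc(OC)cc1)O3)[C@H](c1ccc(OC)cc1)O2 | intermediate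
27 | (BC-5-yl)methanol | OCc1ccc2c(c1)[C@@H](c1cc(OC)cc3c1[C@@H](c1cc(OC)cc(OC)c1)[C@H](c1ccc(OC)cc1)O3)[C@H](c1ccc(OC)cc1)O2 | intermediate
28 | (BC-5-yl)methyl bromide | BrCc1ccc2c(c1)[C@@H](c1cc(OC)cc3c1[C@@H](c1cc(OC)cc(OC)c1)[C@H](c1ccc(OC)cc1)O3)[C@H](c1ccc(OC)cc1)O2 | intermediate
29 | 1-[(2-bromo-3,5-dimethoxyphenyl){2-bromo-4-methoxy-6-[(BC-5-yl)methoxy]phenyl}methylidene]hydrazine | NN=C(c1cc(OC)cc(OC)c1Br)c1c(Br)cc(OC)cc1OCc1ccc2c(c1)[C@@H](c1cc(OC)cc3c1[C@@H](c1cc(OC)cc(OC)c1)[C@H](c1ccc(OC)cc1)O3)[C@H](c1ccc(OC)cc1)O2 | intermediate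
30 | diazo compound from 29 | [N-]=[N+]=C(c1cc(OC)cc(OC)c1Br)c1c(Br)cc(OC)cc1OCc1ccc2c(c1)[C@@H](c1cc(OC)cc3c1[C@@H](c1cc(OC)cc(OC)c1)[C@H](c1ccc(OC)cc1)O3)[C@H](c1ccc(OC)cc1)O2 | intermediate
31 | (2S,3R)-4-bromo-3-(2-bromo-3,5-dimethoxyphenyl)-6-methoxy-2-(BC-5-yl)-2,3-dihydro-1-benzofuran (ring A cis) | COc1cc(OC)c(Br)c(c1)[C@@H]1c2c(cc(OC)cc2Br)O[C@@H]1c1ccc2c(c1)[C@@H](c1cc(OC)cc3c1[C@@H](c1cc(OC)cc(OC)c1)[C@H](c1ccc(OC)cc1)O3)[C@H](c1ccc(OC)cc1)O2 | intermediate
32 | (2R,3R)-4-bromo-3-(2-bromo-3,5-dimethoxyphenyl)-6-methoxy-2-(BC-5-yl)-2,3-dihydro-1-benzofuran (ring A trans) | COc1cc(OC)c(Br)c(c1)[C@@H]1c2c(cc(OC)cc2Br)O[C@H]1c1ccc2c(c1)[C@@H](c1cc(OC)cc3c1[C@@H](c1cc(OC)cc(OC)c1)[C@H](c1ccc(OC)cc1)O3)[C@H](c1ccc(OC)cc1)O2 | intermediate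
33 | 4-(tetrahydro-2H-pyran-2-yloxy)benzaldehyde (racemic) | O=Cc1ccc(OC2CCCCO2)cc1 | starting material
34 | aryllithium from 32, lithiated at C2 of ring D | COc1cc(OC)c([Li])c(c1)[C@@H]1c2c(cc(OC)cc2Br)O[C@H]1c1ccc2c(c1)[C@@H](c1cc(OC)cc3c1[C@@H](c1cc(OC)cc(OC)c1)[C@H](c1ccc(OC)cc1)O3)[C@H](c1ccc(OC)cc1)O2 | intermediate
35 | {2-[(2R,3R)-4-bromo-6-methoxy-2-(BC-5-yl)-2,3-dihydro-1-benzofuran-3-yl]-4,6-dimethoxyphenyl}[4-(tetrahydro-2H-pyran-2-yloxy)phenyl]methanol (epimers at carbinol and acetal carbons) | COc1cc(OC)c(C(O)c2ccc(OC3CCCCO3)cc2)c(c1)[C@@H]1c2c(cc(OC)cc2Br)O[C@H]1c1ccc2c(c1)[C@@H](c1cc(OC)cc3c1[C@@H](c1cc(OC)cc(OC)c1)[C@H](c1ccc(OC)cc1)O3)[C@H](c1ccc(OC)cc1)O2 | intermediate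
36 | lithium alkoxide of 35, lithiated at C4 of ring A | COc1cc(OC)c(C(O[Li])c2ccc(OC3CCCCO3)cc2)c(c1)[C@@H]1c2c(cc(OC)cc2[Li])O[C@H]1c1ccc2c(c1)[C@@H](c1cc(OC)cc3c1[C@@H](c1cc(OC)cc(OC)c1)[C@H](c1ccc(OC)cc1)O3)[C@H](c1ccc(OC)cc1)O2 | intermediate
37 | (2R,3R)-3-(2-{hydroxy[4-(tetrahydro-2H-pyran-2-yloxy)phenyl]methyl}-3,5-dimethoxyphenyl)-6-methoxy-2-(BC-5-yl)-2,3-dihydro-1-benzofuran-4-carbaldehyde (epimers at carbinol and acetal carbons) | COc1cc(OC)c(C(O)c2ccc(OC3CCCCO3)cc2)c(c1)[C@@H]1c2c(cc(OC)cc2C=O)O[C@H]1c1ccc2c(c1)[C@@H](c1cc(OC)cc3c1[C@@H](c1cc(OC)cc(OC)c1)[C@H](c1ccc(OC)cc1)O3)[C@H](c1ccc(OC)cc1)O2 | intermediate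
38 | (2R,3R)-3-{2-[(4-hydroxyphenyl)(4-methylbenzenesulfonyl)methyl]-3,5-dimethoxyphenyl}-6-methoxy-2-(BC-5-yl)-2,3-dihydro-1-benzofuran-4-carbaldehyde (epimers at the sulfone carbon) | COc1cc(OC)c(C(c2ccc(O)cc2)S(=O)(=O)c2ccc(C)cc2)c(c1)[C@@H]1c2c(cc(OC)cc2C=O)O[C@H]1c1ccc2c(c1)[C@@H](c1cc(OC)cc3c1[C@@H](c1cc(OC)cc(OC)c1)[C@H](c1ccc(OC)cc1)O3)[C@H](c1ccc(OC)cc1)O2 | intermediate
39 | para-quinone methide aldehyde, (2R,3R)-3-{3,5-dimethoxy-2-[(4-oxocyclohexa-2,5-dien-1-ylidene)methyl]phenyl}-6-methoxy-2-(BC-5-yl)-2,3-dihydro-1-benzofuran-4-carbaldehyde | O=C1C=CC(=Cc2c(OC)cc(OC)cc2[C@@H]2c3c(cc(OC)cc3C=O)O[C@H]2c2ccc3c(c2)[C@@H](c2cc(OC)cc4c2[C@@H](c2cc(OC)cc(OC)c2)[C@H](c2ccc(OC)cc2)O4)[C@H](c2ccc(OC)cc2)O3)C=C1 | intermediate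
40 | octa-O-methyl cycloheptanone with free 4-hydroxyphenyl group, C-α (R) | Oc1ccc([C@@H]2c3c(OC)cc(OC)cc3[C@@H]3c4c(cc(OC)cc4C2=O)O[C@H]3c2ccc3c(c2)[C@@H](c2cc(OC)cc4c2[C@@H](c2cc(OC)cc(OC)c2)[C@H](c2ccc(OC)cc2)O4)[C@H](c2ccc(OC)cc2)O3)cc1 | intermediate
41 | octa-O-methyl trans carbinol, C-α (R), C-β (S) | Oc1ccc([C@@H]2c3c(OC)cc(OC)cc3[C@@H]3c4c(cc(OC)cc4[C@H]2O)O[C@H]3c2ccc3c(c2)[C@@H](c2cc(OC)cc4c2[C@@H](c2cc(OC)cc(OC)c2)[C@H](c2ccc(OC)cc2)O4)[C@H](c2ccc(OC)cc2)O3)cc1 | intermediate
42 | CNP0132116.1 (rings A, B and C each 2R,3R; C-α R; C-β S) | Oc1ccc([C@@H]2c3c(O)cc(O)cc3[C@@H]3c4c(cc(O)cc4[C@H]2O)O[C@H]3c2ccc3c(c2)[C@@H](c2cc(O)cc4c2[C@@H](c2cc(O)cc(O)c2)[C@H](c2ccc(O)cc2)O4)[C@H](c2ccc(O)cc2)O3)cc1 | target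

## Step count and least certain steps

Total step count: 26. Longest linear sequence: 25 steps (steps 1–9 and 11–26); step 10 is the only side branch.

Step 24 (key step). The seven-membered closure may be too slow, so that the quinone methide is consumed by bimolecular paths (re-addition of sulfinate, addition of the carbene, oligomerisation) or the aldehyde undergoes benzoin-type coupling. Fallback: it sets out from 38. After deprotonation with Cs2CO3, SmI2 in THF/HMPA at −78 °C reduces the aldehyde/quinone methide pair and couples C-β to C-α reductively (ketyl–alkene or Barbier-type cyclisation), giving the cycloheptanol as a mixture of epimers at both new centres, F1. Heating F1 with Al(OiPr)3, 2-propanol and a little acetone equilibrates it through ketone 40 (Oppenauer and Meerwein–Ponndorf–Verley hydride transfer) and brings it back to the route at 41.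

Step 19 (ring A insertion; step 7 is its rehearsal on the same carbene). The diazo carbon carries three ortho substituents, so formation of the metal carbene may be slow. Thermal loss of nitrogen or azine formation could then compete, and the selectivity given by the catalyst would be lost. Fallback: it sets out from 7 and 28 and uses no carbene. NaBH4 reduces 7 to (2-bromo-3,5-dimethoxyphenyl)(2-bromo-6-hydroxy-4-methoxyphenyl)methanol F2, and sodium 4-methylbenzenesulfinate in formic acid converts it into the 2-[aryl(sulfonyl)methyl]phenol F3. Bromide 28 and tetrahydrothiophene give the sulfonium bromide F4. Cs2CO3 then releases the ortho-quinone methide from F3 and the benzylic ylide from F4, and their [4+1] annulation (conjugate addition, then displacement of the sulfide by the phenoxide) closes ring A trans. The fallback returns to the route at 32. Because the sulfide is achiral, 32 has to be separated by chromatography from the trans isomer of opposite ring A configuration, F5; a chiral sulfide such as isothiocineole could be used to bias the ratio.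

Step 21 (selective exchange; step 9 is its rehearsal). Exchange may occur at both bromides or at the wrong one, giving double addition or mixtures. Fallback: it sets out from 32 and differentiates the bromides by steric hindrance towards palladium instead. Suzuki–Miyaura coupling with potassium vinyltrifluoroborate (Pd(OAc)2, a bulky biaryl phosphine, Cs2CO3) at the less hindered bromide on C4 of ring A gives the 4-vinyl bromide F6. The single remaining bromide is exchanged with t-BuLi and added to 33 to give the vinyl benzhydrol F7. Lemieux–Johnson cleavage (OsO4 cat., NaIO4) of the vinyl group returns to the route at 37.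

Step 15 (epimerisation of ring B). The cation at C2 of ring B lies seven atoms from the nucleophilic 3,5-dimethoxyphenyl ring of ring C, so Friedel–Crafts capture to a seven-membered ring could compete with re-closure. Fallback: it sets out from 15 and closes ring B trans under basic conditions. The aryllithium from 15 is added to 5-bromo-2-(methoxymethoxy)benzaldehyde F8 (from 16 and chloromethyl methyl ether) to give carbinol F9. Sodium 4-methylbenzenesulfinate with CF3CO2H removes the acetal and gives the sulfone phenol F10. With (4-methoxybenzyl)tetrahydrothiophenium chloride F11 (from 9 and tetrahydrothiophene) and Cs2CO3, the [4+1] annulation of ortho-quinone methide and ylide returns to the route at 24, after separation from the ring B diastereomer F12.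

Step 26 (global demethylation). The benzylic carbinol may ionise under BBr3, leading to bromide formation, elimination or capture by a neighbouring ring. Fallback: it sets out from 41. Ac2O and pyridine give the diacetate F13 (phenol and carbinol acetylated), whose C-β–O bond is deactivated towards ionisation. BBr3 then cleaves the methyl ethers to the octaphenol diacetate F14, and K2CO3 in methanol removes both acetates and returns to the route at 42.

## Further compounds

F1 | step 24 | octa-O-methyl cycloheptanol, mixture of epimers at C-α and C-β | Oc1ccc(C2c3c(OC)cc(OC)cc3[C@@H]3c4c(cc(OC)cc4C2O)O[C@H]3c2ccc3c(c2)[C@@H](c2cc(OC)cc4c2[C@@H](c2cc(OC)cc(OC)c2)[C@H](c2ccc(OC)cc2)O4)[C@H](c2ccc(OC)cc2)O3)cc1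
F2 | step 19 | (2-bromo-3,5-dimethoxyphenyl)(2-bromo-6-hydroxy-4-methoxyphenyl)methanol (racemic) | OC(c1cc(OC)cc(OC)c1Br)c1c(Br)cc(OC)cc1O
F3 | step 19 | 3-bromo-2-[(2-bromo-3,5-dimethoxyphenyl)(4-methylbenzenesulfonyl)methyl]-5-methoxyphenol (racemic) | Cc1ccc(cc1)S(=O)(=O)C(c1cc(OC)cc(OC)c1Br)c1c(Br)cc(OC)cc1O
F4 | step 19 | 1-[(BC-5-yl)methyl]tetrahydrothiophenium bromide | [Br-].C1CC[S+](C1)Cc1ccc2c(c1)[C@@H](c1cc(OC)cc3c1[C@@H](c1cc(OC)cc(OC)c1)[C@H](c1ccc(OC)cc1)O3)[C@H](c1ccc(OC)cc1)O2
F5 | step 19 | (2S,3S)-4-bromo-3-(2-bromo-3,5-dimethoxyphenyl)-6-methoxy-2-(BC-5-yl)-2,3-dihydro-1-benzofuran (ring A trans, opposite configuration) | COc1cc(OC)c(Br)c(c1)[C@H]1c2c(cc(OC)cc2Br)O[C@@H]1c1ccc2c(c1)[C@@H](c1cc(OC)cc3c1[C@@H](c1cc(OC)cc(OC)c1)[C@H](c1ccc(OC)cc1)O3)[C@H](c1ccc(OC)cc1)O2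
F6 | step 21 | (2R,3S)-3-(2-bromo-3,5-dimethoxyphenyl)-4-ethenyl-6-methoxy-2-(BC-5-yl)-2,3-dihydro-1-benzofuran | COc1cc(OC)c(Br)c(c1)[C@@H]1c2c(cc(OC)cc2C=C)O[C@H]1c1ccc2c(c1)[C@@H](c1cc(OC)cc3c1[C@@H](c1cc(OC)cc(OC)c1)[C@H](c1ccc(OC)cc1)O3)[C@H](c1ccc(OC)cc1)O2
F7 | step 21 | {2-[(2R,3R)-4-ethenyl-6-methoxy-2-(BC-5-yl)-2,3-dihydro-1-benzofuran-3-yl]-4,6-dimethoxyphenyl}[4-(tetrahydro-2H-pyran-2-yloxy)phenyl]methanol (epimers at carbinol and acetal carbons) | COc1cc(OC)c(C(O)c2ccc(OC3CCCCO3)cc2)c(c1)[C@@H]1c2c(cc(OC)cc2C=C)O[C@H]1c1ccc2c(c1)[C@@H](c1cc(OC)cc3c1[C@@H](c1cc(OC)cc(OC)c1)[C@H](c1ccc(OC)cc1)O3)[C@H](c1ccc(OC)cc1)O2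
F8 | step 15 | 5-bromo-2-(methoxymethoxy)benzaldehyde | O=Cc1cc(Br)ccc1OCOC
F9 | step 15 | [5-bromo-2-(methoxymethoxy)phenyl][(2R,3R)-3-(3,5-dimethoxyphenyl)-6-methoxy-2-(4-methoxyphenyl)-2,3-dihydro-1-benzofuran-4-yl]methanol (carbinol epimers) | OC(c1cc(Br)ccc1OCOC)c1cc(OC)cc2c1[C@@H](c1cc(OC)cc(OC)c1)[C@H](c1ccc(OC)cc1)O2
F10 | step 15 | 4-bromo-2-{[(2R,3R)-3-(3,5-dimethoxyphenyl)-6-methoxy-2-(4-methoxyphenyl)-2,3-dihydro-1-benzofuran-4-yl](4-methylbenzenesulfonyl)methyl}phenol (epimers at the sulfone carbon) | Cc1ccc(cc1)S(=O)(=O)C(c1cc(Br)ccc1O)c1cc(OC)cc2c1[C@@H](c1cc(OC)cc(OC)c1)[C@H](c1ccc(OC)cc1)O2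
F11 | step 15 | 1-(4-methoxybenzyl)tetrahydrothiophenium chloride | COc1ccc(C[S+]2CCCC2)cc1.[Cl-]
F12 | step 15 | (2S,3S)-5-bromo-3-[(2R,3R)-3-(3,5-dimethoxyphenyl)-6-methoxy-2-(4-methoxyphenyl)-2,3-dihydro-1-benzofuran-4-yl]-2-(4-methoxyphenyl)-2,3-dihydro-1-benzofuran (ring B trans, opposite configuration) | Brc1ccc2c(c1)[C@H](c1cc(OC)cc3c1[C@@H](c1cc(OC)cc(OC)c1)[C@H](c1ccc(OC)cc1)O3)[C@@H](c1ccc(OC)cc1)O2
F13 | step 26 | diacetate of 41 (acetates on the 4-hydroxyphenyl oxygen and on the C-β oxygen) | CC(=O)Oc1ccc([C@@H]2c3c(OC)cc(OC)cc3[C@@H]3c4c(cc(OC)cc4[C@H]2OC(C)=O)O[C@H]3c2ccc3c(c2)[C@@H](c2cc(OC)cc4c2[C@@H](c2cc(OC)cc(OC)c2)[C@H](c2ccc(OC)cc2)O4)[C@H](c2ccc(OC)cc2)O3)cc1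
F14 | step 26 | octaphenol diacetate (all eight methyl ethers of F13 cleaved) | CC(=O)Oc1ccc([C@@H]2c3c(O)cc(O)cc3[C@@H]3c4c(cc(O)cc4[C@H]2OC(C)=O)O[C@H]3c2ccc3c(c2)[C@@H](c2cc(O)cc4c2[C@@H](c2cc(O)cc(O)c2)[C@H](c2ccc(O)cc2)O4)[C@H](c2ccc(O)cc2)O3)cc1
A1 | alternative 1 | triaryl ethyl pinacol boronate | COc1ccc([C@H](c2c(OC)cc(OC)cc2C(OC)OC)[C@H](B2OC(C)(C)C(C)(C)O2)c2cc(OC)cc(OCOC)c2)cc1
A2 | alternative 2 | ring B bromide carrying the new benzylated resorcinol ring | Brc1ccc2c(c1)[C@@H](c1cc(O[Si](C(C)C)(C(C)C)C(C)C)cc(O)c1Cc1cc(OC)cc(OC)c1)[C@H](c1ccc(OC)cc1)O2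
A3 | alternative 3 | ring B aryl bromide holding rings B and C (identical with 24) | Brc1ccc2c(c1)[C@@H](c1cc(OC)cc3c1[C@@H](c1cc(OC)cc(OC)c1)[C@H](c1ccc(OC)cc1)O3)[C@H](c1ccc(OC)cc1)O2
A4 | alternative 3 | diol diphenol, open-chain precursor of A3 (carbinol configurations not defined) | Brc1ccc(O)c(c1)[C@H](C(O)c1ccc(OC)cc1)c1cc(OC)cc(O)c1[C@H](C(O)c1ccc(OC)cc1)c1cc(OC)cc(OC)c1
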